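**Strategy.** The route rests on the N1–C2 disconnection of the pyrrole ring. In the target, C2 bears bromine directly beside N1, so C2 is brought in as the CBr2 end of a gem-dibromoolefin. A base-induced, metal-free closure of a tosylamide nitrogen onto that carbon forms N1–C2, builds the five-membered ring and retains exactly one bromine at C2 in a single operation, while the C4 and C7 bromines of the benzene ring are carried through untouched. The precursor is a 3,6-dibromo-2-(2,2-dibromovinyl)aniline as its N-tosyl derivative, made from a fluoroarene in three steps. Detosylation and chlorination at the free C3 finish the synthesis.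

Key step: step 4

Remark: indole numbering (N1, C2, C3, C3a, C4–C7, C7a) is used. The target is 2,4,7-tribromo-3-chloro-1H-indole and has no stereocentre, so no stereocontrol is needed. Equivalents are planning values.

**Step 1**
Reactants: 1 1,4-dibromo-2-fluorobenzene; 2 N,N-dimethylformamide
Product: 5 3,6-dibromo-2-fluorobenzaldehyde, via aryllithium 3 (not isolated), via lithium hemiaminolate 4 (not isolated)
Conditions: LiN(iPr)2 (1.1 equiv), THF, −78 °C; DMF (1.5 equiv), −78 °C; aq. HCl quench
Reagents that add atoms: N,N-dimethylformamide (compound 2), CN(C)C=O
Why: Directed ortho-lithiation followed by formylation: the hydrogen flanked by fluorine and bromine is by far the most acidic, the amide base should remove it at −78 °C without bromine–lithium exchange or halogen migration, and the aryllithium adds to DMF to give a hemiaminolate that releases the aldehyde on acidic work-up.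

**Step 2**
Reactants: 5 3,6-dibromo-2-fluorobenzaldehyde; 6 4-methylbenzenesulfonamide
Product: 7 N-(3,6-dibromo-2-formylphenyl)-4-methylbenzenesulfonamide
Conditions: TsNH2 (1.5 equiv), K2CO3 (2.5 equiv), DMSO, 90 °C; dilute aq. HCl work-up
Reagents that add atoms: 4-methylbenzenesulfonamide (compound 6), Cc1ccc(cc1)S(N)(=O)=O
Why: Nucleophilic aromatic substitution (SNAr): the fluoride is ortho to the formyl group and further activated by the neighbouring bromine, fluoride leaves far faster than bromide in an addition-limited SNAr, and the product sits in the flask as its sulfonamidate anion, which shuts off any second substitution.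

**Step 3**
Reactants: 7 N-(3,6-dibromo-2-formylphenyl)-4-methylbenzenesulfonamide; 8 carbon tetrabromide
Product: 9 N-[3,6-dibromo-2-(2,2-dibromoethenyl)phenyl]-4-methylbenzenesulfonamide
Conditions: CBr4 (2 equiv), PPh3 (4 equiv), CH2Cl2, 0 °C to rt
Reagents that add atoms: carbon tetrabromide (compound 8), BrC(Br)(Br)Br
Why: Ramirez gem-dibromoolefination (first stage of the Corey–Fuchs sequence): Ph3P=CBr2 made in the flask from CBr4 and PPh3 converts the formyl group into the dibromovinyl group in a Wittig-type reaction under cold, non-basic conditions that leave the aryl bromides and the sulfonamide alone, and the excess of reagent makes up for any ylide protonated by the acidic N–H.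

**Step 4**
Reactants: 9 N-[3,6-dibromo-2-(2,2-dibromoethenyl)phenyl]-4-methylbenzenesulfonamide
Product: 11 2,4,7-tribromo-1-(4-methylbenzenesulfonyl)-1H-indole, via bromoalkyne 10 (not isolated)
Conditions: Cs2CO3 (2 equiv), dry DMSO, 80 °C, N2
Reagents that add atoms: none
Why: Cs2CO3 deprotonates the sulfonamide and removes HBr from the dibromoolefin by anti elimination to give bromoalkyne 10, whose bromine-bearing carbon is attacked by the nitrogen anion, and protonation of the resulting C3 anion gives the 2-bromoindole; a direct addition–elimination at the CBr2 carbon would lead to the same product. The closest known reaction type is the carbonate-promoted cyclisation of N-sulfonyl 2-(2,2-dibromovinyl)anilines to 2-bromoindoles. The pyrrole ring closes in a 5-endo-dig mode through the N1–C2 bond, the only alternative (attack at the inner alkyne carbon) being a strained 4-exo closure. No stereocentre is formed. The step needs chemoselectivity among four C–Br bonds, and the absence of any transition metal secures it: the two aryl bromides cannot undergo substitution, the vinylic CBr2 carbon is the only electrophile, and after loss of one bromide the remaining C2–Br is an unactivated heteroaryl bromide. Should some tosyl group be lost in the hot basic medium, the N–H indole formed is simply the product of step 5.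

**Step 5**
Reactants: 11 2,4,7-tribromo-1-(4-methylbenzenesulfonyl)-1H-indole
Product: 12 2,4,7-tribromo-1H-indole
Conditions: Bu4NF (TBAF, 1 M in THF, 3 equiv), THF, 65 °C; aqueous work-up
Reagents that add atoms: none
Why: Fluoride-induced N-desulfonylation: fluoride attacks sulfur and expels the indolide, a good leaving group here because three bromines stabilise the anion and the sulfonyl group is squeezed between the C2 and C7 bromines, while the C–Br bonds are inert to fluoride.

**Step 6**
Reactants: 12 2,4,7-tribromo-1H-indole; 13 N-chlorosuccinimide
Product: 14 2,4,7-tribromo-3-chloro-1H-indole (the target)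
Conditions: NCS (1.05 equiv), DMF, 0 °C to rt, dark
Reagents that add atoms: N-chlorosuccinimide (compound 13), ClN1C(=O)CCC1=O
Why: Electrophilic aromatic substitution: C3 is the only unsubstituted and the most nucleophilic position of the pyrrole ring, the benzene ring is deactivated by its two bromines, and one equivalent of NCS at low temperature should stop at monochlorination.

**Compound list**
1 | 1,4-dibromo-2-fluorobenzene | Fc1cc(Br)ccc1Br | starting material
2 | N,N-dimethylformamide | CN(C)C=O | starting material
3 | (3,6-dibromo-2-fluorophenyl)lithium | [Li]c1c(F)c(Br)ccc1Br | intermediate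
4 | lithium (3,6-dibromo-2-fluorophenyl)(dimethylamino)methanolate (racemic, transient) | [Li]OC(N(C)C)c1c(F)c(Br)ccc1Br | intermediate
5 | 3,6-dibromo-2-fluorobenzaldehyde | O=Cc1c(F)c(Br)ccc1Br | intermediate
6 | 4-methylbenzenesulfonamide | Cc1ccc(cc1)S(N)(=O)=O | starting material
7 | N-(3,6-dibromo-2-formylphenyl)-4-methylbenzenesulfonamide | Cc1ccc(cc1)S(=O)(=O)Nc1c(Br)ccc(Br)c1C=O | intermediate
8 | carbon tetrabromide | BrC(Br)(Br)Br | starting material
9 | N-[3,6-dibromo-2-(2,2-dibromoethenyl)phenyl]-4-methylbenzenesulfonamide | Cc1ccc(cc1)S(=O)(=O)Nc1c(Br)ccc(Br)c1C=C(Br)Br | intermediate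
10 | N-[3,6-dibromo-2-(bromoethynyl)phenyl]-4-methylbenzenesulfonamide (present as its caesium salt) | Cc1ccc(cc1)S(=O)(=O)Nc1c(Br)ccc(Br)c1C#CBr | intermediate
11 | 2,4,7-tribromo-1-(4-methylbenzenesulfonyl)-1H-indole | Cc1ccc(cc1)S(=O)(=O)n1c(Br)cc2c(Br)ccc(Br)c21 | intermediate
12 | 2,4,7-tribromo-1H-indole | Brc1cc2c(Br)ccc(Br)c2[nH]1 | intermediate
13 | N-chlorosuccinimide | ClN1C(=O)CCC1=O | starting material
14 | 2,4,7-tribromo-3-chloro-1H-indole | Clc1c(Br)[nH]c2c(Br)ccc(Br)c12 | target

**Totals**
Total step count: 6.
Longest linear sequence: 6 steps (1 → 5 → 7 → 9 → 11 → 12 → 14).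

**Steps most likely to fail**

Step 4 (key step). The ring closure may stall after dehydrobromination, because the sulfonamide nitrogen is flanked on both sides and may add only slowly to the bromoalkyne. Premature loss of the tosyl group may also expose the product to the hot base. The fallback sets out from compound 7 and comes back at compound 11; it puts the C2 bromine on after the ring has been made. Wittig methylenation of 7 (Ph3PCH3Br, KOtBu in excess to cover the N–H, THF) should give N-(3,6-dibromo-2-ethenylphenyl)-4-methylbenzenesulfonamide F1. An oxidative aza-Wacker closure (Hegedus indole synthesis; catalytic PdCl2(MeCN)2, a divalent palladium salt, with p-benzoquinone and LiCl in THF at reflux) tolerates an aryl bromide next to the vinyl group and should give 4,7-dibromo-1-(4-methylbenzenesulfonyl)-1H-indole F2. Sulfonyl-directed lithiation at C2 with LiN(iPr)2 in THF at −78 °C and a quench with 1,2-dibromo-1,1,2,2-tetrachloroethane should then deliver 11.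

Step 3. Protonation of the ylide by the acidic N–H and slow addition to a formyl group shielded by two ortho substituents may leave the aldehyde unconverted. The fallback sets out from compound 7 and comes back at compound 9 without any phosphorus ylide. Condensation with hydrazine hydrate in ethanol should give the hydrazone N-{3,6-dibromo-2-[(E)-hydrazinylidenemethyl]phenyl}-4-methylbenzenesulfonamide F3. Copper-catalysed olefination of this N-unsubstituted hydrazone with CBr4 (compound 8; CuCl, a monovalent copper salt, 10 mol%, aqueous NH3, DMSO, rt) should then give 9 with loss of dinitrogen.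

Step 2. Displacement of a fluoride wedged between a bromine and the formyl group by the bulky, weakly nucleophilic tosylamide anion may be sluggish, and condensation at the aldehyde may compete. The fallback sets out from compound 5 and comes back at compound 7; nitrogen enters as a small, strong nucleophile and is sulfonylated afterwards. NaN3 in DMSO at 60 °C should give 2-azido-3,6-dibromobenzaldehyde F4. Reduction with SnCl2·2H2O in ethyl acetate at rt should give 2-amino-3,6-dibromobenzaldehyde F5. Sulfonylation with 4-methylbenzenesulfonyl chloride in pyridine should then give 7.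

**Further compounds**
F1 | step 4 | N-(3,6-dibromo-2-ethenylphenyl)-4-methylbenzenesulfonamide | Cc1ccc(cc1)S(=O)(=O)Nc1c(Br)ccc(Br)c1C=C
F2 | step 4 | 4,7-dibromo-1-(4-methylbenzenesulfonyl)-1H-indole | Cc1ccc(cc1)S(=O)(=O)n1ccc2c(Br)ccc(Br)c21
F3 | step 3 | N-{3,6-dibromo-2-[(E)-hydrazinylidenemethyl]phenyl}-4-methylbenzenesulfonamide | Cc1ccc(cc1)S(=O)(=O)Nc1c(Br)ccc(Br)c1/C=N/N
F4 | step 2 | 2-azido-3,6-dibromobenzaldehyde | [N-]=[N+]=Nc1c(Br)ccc(Br)c1C=O
F5 | step 2 | 2-amino-3,6-dibromobenzaldehyde | Nc1c(Br)ccc(Br)c1C=O
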